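**Strategy.** The linker–hydroazulene bond is made late by aldol condensation, so everything rests on the oxepane–cyclohexane half. Its rings A (oxepane) and B (cyclohexane) are trans-fused, with O1 bridging C2 (the C(CH3)2 carbon) and the fusion CH C9a, and the methyl-bearing fusion carbon C5a bonded to C6, the CH that carries the linker: the pattern left when two 1,5-related epoxides are opened one after the other. One silyl triflate operation on an acyclic diepoxide forms O1–C2 and C5a–C6, both rings and two stereocentres. The precursor is the (S,S,S)-diepoxide of geranylacetone whose ketone is held as a (Z)-triethylsilyl enol ether bearing a 2-benzyloxyethyl arm.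

Key step: step 5

Remark: locants of the ring A/B half follow 1-benzoxepine numbering and those of the other half azulene numbering; the L-fructose-derived Shi ketone and (S)-(−)-limonene are taken as purchasable.

**Ring A/B half (steps 1–9)**

Step 1
Reactants: 1 geranylacetone
Product: 4 (S,S,S)-diepoxy ketone, via terminal monoepoxide 2 (not isolated), via internal monoepoxide 3 (not isolated)
Conditions: L-fructose-derived Shi ketone (0.3 equiv), Oxone (2KHSO5·KHSO4·K2SO4), K2CO3, Bu4NHSO4, MeCN/CH2(OMe)2, aq. Na2B4O7–Na2EDTA buffer, 0 °C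
Reagents that add atoms: potassium peroxymonosulfate (active part of Oxone) [K+].[O-]S(=O)(=O)OO
Why: Shi asymmetric epoxidation, in which the chiral dioxirane attacks both electron-rich trisubstituted alkenes through the spiro transition state from the same face, which with the L-fructose-derived ketone should give the (S,S) and (S) epoxides, while the unactivated methyl ketone is a poor dioxirane precursor and should survive at 0 °C.

Step 2
Reactants: 4 (S,S,S)-diepoxy ketone; 5 benzyloxyacetaldehyde
Product: 7 aldol adduct, via lithium enolate 6 (not isolated)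
Conditions: LiN(i-Pr)2, THF, −78 °C; then 5, −78 °C
Reagents that add atoms: none
Why: Kinetic deprotonation on the methyl side of the ketone and aldol addition bring in both arm carbons at −78 °C, where lithium enolates do not open trisubstituted epoxides; the new carbinol centre is destroyed in step 3.

Step 3
Reactants: 7 aldol adduct
Product: 9 (E)-enone, via mesylate 8 (not isolated)
Conditions: MsCl, Et3N, CH2Cl2, 0 °C to rt
Reagents that add atoms: none
Why: Mesylation and E1cB elimination complete the aldol condensation and give the conjugated (E)-enone under conditions too mild to touch the epoxides.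

Step 4
Reactants: 9 (E)-enone
Product: 10 (Z)-triethylsilyl enol ether
Conditions: Et3SiH, RhCl(PPh3)3 (2 mol %), toluene, 50 °C
Reagents that add atoms: triethylsilane CC[SiH](CC)CC
Why: Rhodium-catalysed 1,4-hydrosilylation of the s-cis enone puts silicon on oxygen and hydrogen on the β-carbon, which fixes both the position and the (Z) geometry of the enol silane, something enolisation of the saturated ketone could not do.

Step 5
Reactants: 10 (Z)-triethylsilyl enol ether
Product: 13 trans-fused oxepane–cyclohexanone, via epoxonium triflate 11 (not isolated), via silyloxocarbenium triflate 12 (not isolated)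
Conditions: Et3SiOTf (1.1 equiv), 2,6-di-tert-butyl-4-methylpyridine, CH2Cl2, −78 °C; aq. NaHCO3
Reagents that add atoms: triethylsilyl trifluoromethanesulfonate CC[Si](CC)(CC)OS(=O)(=O)C(F)(F)F
Why: Et3SiOTf silylates the terminal epoxide, the oxygen of the inner epoxide opens it at the tertiary carbon C2 to give the bicyclic epoxonium ion 11, the enol silane carbon opens 11 at the methyl-bearing carbon C5a with inversion, and the silyloxocarbenium ion 12 hands its Et3Si group back to triflate. The closest known reaction type is the silyl triflate-promoted tandem oxa- and carbacyclisation of 1,5-diepoxides terminated by enol silanes, a relative of epoxide-initiated polyene cyclisation. Ring A closes by endo attack of oxygen at C2 (six-membered epoxonium) and becomes the oxepane when the O1–C5a bond breaks, a 7-endo opening overall; ring B closes by a 6-(enolendo)-exo-tet attack through a chair. C5a is set by the anti, SN2-like opening of the (S,S)-epoxide made from the (E)-alkene, which forces the trans fusion, and C6 by the (Z) geometry of the enol silane in the chair, which places the arm equatorial; C3 and C9a are carried over from the epoxides, and C6, being α to the new ketone, can be converged with base if any axial epimer forms. The step needs activation at the terminal epoxide and C- rather than O-alkylation: both epoxides open at their tertiary carbons, only the epoxonium carbon C5a lies six atoms from the nucleophilic carbon, and −78 °C with a hindered pyridine keeps proton loss and 1,2-shifts of the oxonium ions in check. Because promoter and enol ether carry the same Et3Si group the step is a net isomerisation that should give one silyl ether and not a mixture.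

Step 6
Reactants: 13 trans-fused oxepane–cyclohexanone
Product: 14 tertiary alcohol
Conditions: MeMgBr, CeCl3, THF, −78 °C
Reagents that add atoms: methylmagnesium bromide C[Mg]Br
Why: Organocerium 1,2-addition, in which the axial C5a methyl blocks the axial trajectory (1,3-diaxial) so that the methyl group should enter equatorially and leave the hydroxyl axial (7R), while the weakly basic reagent should neither enolise the ketone nor epimerise C6.

Step 7
Reactants: 14 tertiary alcohol
Product: 15 bis(triethylsilyl) ether
Conditions: Et3SiOTf, 2,6-lutidine, CH2Cl2, 0 °C to rt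
Reagents that add atoms: triethylsilyl trifluoromethanesulfonate CC[Si](CC)(CC)OS(=O)(=O)C(F)(F)F
Why: Silyl triflate silylation of the hindered tertiary alcohol, needed because a free hydroxyl would trap the later aldehyde as a five-membered lactol.

Step 8
Reactants: 15 bis(triethylsilyl) ether
Product: 16 primary alcohol
Conditions: H2 (1 atm), Pd/C, EtOAc, rt
Reagents that add atoms: none
Why: Hydrogenolysis of the benzyl ether over palladium, with no alkene present and triethylsilyl ethers stable in ethyl acetate.

Step 9
Reactants: 16 primary alcohol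
Product: 17 aldehyde
Conditions: Dess–Martin periodinane, NaHCO3, CH2Cl2, rt
Reagents that add atoms: none
Why: Dess–Martin oxidation of the only free (primary) alcohol to the aldehyde under buffered, non-epimerising conditions.

**Hydroazulene half (steps 10–20)**

Step 10
Reactants: 18 (S)-(−)-limonene
Product: 20 keto aldehyde, via ozonide 19 (not isolated)
Conditions: O3 (1 equiv), CH2Cl2, −78 °C; then Me2S, −78 °C to rt
Reagents that add atoms: ozone [O-][O+]=O
Why: Ozonolysis with one equivalent of ozone cleaves the more electron-rich trisubstituted ring alkene in preference to the 1,1-disubstituted isopropenyl group, and the stereocentre is not involved.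

Step 11
Reactants: 20 keto aldehyde
Product: 22 cyclopentene carbaldehyde, via aldol 21 (not isolated)
Conditions: piperidine, AcOH, toluene, 80 °C
Reagents that add atoms: none
Why: Intramolecular aldol condensation through the aldehyde enamine closes the five-membered ring onto the ketone and dehydrates to the conjugated enal, the stereocentre β to the aldehyde being untouched.

Step 12
Reactants: 22 cyclopentene carbaldehyde
Product: 23 epoxy aldehyde
Conditions: 30% aq. H2O2, NaOH (cat.), MeOH, 0 °C
Reagents that add atoms: hydrogen peroxide OO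
Why: Weitz–Scheffer nucleophilic epoxidation of the enal, in which ring closure of the hydroperoxide adduct should occur on the face opposite the adjacent isopropenyl group and so set the future carbinol carbon C1, while the isolated isopropenyl alkene is inert to hydroperoxide anion.

Step 13
Reactants: 23 epoxy aldehyde
Product: 24 epoxy carbinol
Conditions: MeMgBr, THF, −78 °C
Reagents that add atoms: methylmagnesium bromide C[Mg]Br
Why: Grignard 1,2-addition to the aldehyde at low temperature is faster than any epoxide opening, and the carbinol configuration is irrelevant because it is oxidised in step 14.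

Step 14
Reactants: 24 epoxy carbinol
Product: 25 epoxy methyl ketone
Conditions: Dess–Martin periodinane, NaHCO3, CH2Cl2, rt
Reagents that add atoms: none
Why: Dess–Martin oxidation of the secondary alcohol gives the methyl ketone without touching epoxide or alkene.

Step 15
Reactants: 25 epoxy methyl ketone
Product: 27 hydroxy ketone, via lithium enolate 26 (not isolated)
Conditions: LiN(i-Pr)2, THF, −78 °C; then acrolein, −78 °C
Reagents that add atoms: acrolein C=CC=O
Why: The methyl group is the only enolisable position, so enolate formation and aldol 1,2-addition to acrolein are regiochemically unambiguous, and the carbinol centre is oxidised in step 18.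

Step 16
Reactants: 27 hydroxy ketone
Product: 28 bicyclic epoxy ketone
Conditions: second-generation Grubbs catalyst (5 mol %), CH2Cl2, 40 °C
Reagents that add atoms: none
Why: Ring-closing metathesis between the vinyl carbinol and the isopropenyl group, held cis on the cyclopentane, forms the seven-membered ring with a trisubstituted alkene and is driven by loss of ethylene.

Step 17
Reactants: 28 bicyclic epoxy ketone
Product: 30 diene diol, via epoxy hydrazone 29 (not isolated)
Conditions: N2H4·H2O, AcOH (cat.), MeOH, 0 °C to rt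
Reagents that add atoms: none
Why: Wharton transposition, in which the epoxy hydrazone fragments with loss of nitrogen to the tertiary allylic alcohol and the ring-fusion alkene, the C1–O bond set in step 12 being carried through unchanged.

Step 18
Reactants: 30 diene diol
Product: 31 dienone
Conditions: MnO2, CH2Cl2, rt
Reagents that add atoms: none
Why: Manganese dioxide oxidises the secondary allylic alcohol to the enone and leaves the tertiary allylic alcohol alone.

Step 19
Reactants: 31 dienone
Product: 32 cis-fused hydroazulenone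
Conditions: H2 (1 atm), [Ir(cod)(PCy3)(py)]PF6 (5 mol %), CH2Cl2, 0 °C to rt
Reagents that add atoms: none
Why: Hydroxyl-directed homogeneous hydrogenation, in which iridium bound to the tertiary hydroxyl should deliver hydrogen to the same face of the neighbouring trisubstituted alkene and so make H-8a cis to the hydroxyl and to H-3a (cis ring fusion), while the undirected, electron-poor enone alkene is a poor substrate for the cationic catalyst.

Step 20
Reactants: 32 cis-fused hydroazulenone
Product: 33 bis(trimethylsilyl) enol ether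
Conditions: Me2CuLi (3 equiv), Me3SiCl, Et3N, THF, −78 to −20 °C
Reagents that add atoms: lithium dimethylcuprate C[Cu-]C.[Li+]; chlorotrimethylsilane C[Si](C)(C)Cl
Why: Silyl chloride-accelerated cuprate conjugate addition to the β-methyl enone creates the gem-dimethyl carbon C4 (not stereogenic) and stores the enolate regiospecifically on the C5 side as its silyl ether, the tertiary alkoxide being silylated in the same flask.

**Union and end game (steps 21–27)**

Step 21
Reactants: 33 bis(trimethylsilyl) enol ether; 17 aldehyde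
Product: 35 coupled aldol, via lithium enolate 34 (not isolated)
Conditions: MeLi, THF, 0 °C; then 17, −78 °C
Reagents that add atoms: none
Why: Methyllithium cleaves the enol silane to the regiodefined lithium enolate, which undergoes aldol addition to the aldehyde at −78 °C before it can equilibrate; both new centres are removed or reset in steps 22 and 23.

Step 22
Reactants: 35 coupled aldol
Product: 37 alkylidene ketone, via mesylate 36 (not isolated)
Conditions: MsCl, Et3N, CH2Cl2, 0 °C; then DBU, rt
Reagents that add atoms: none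
Why: Mesylation and base-induced E1cB elimination give the α-alkylidene ketone, whose geometry is of no consequence.

Step 23
Reactants: 37 alkylidene ketone
Product: 38 saturated ketone
Conditions: H2 (1 atm), Pd/C, EtOAc, rt
Reagents that add atoms: none
Why: Heterogeneous hydrogenation of the exocyclic enone alkene should take place on the convex face of the cis-fused hydroazulenone (the face of H-3a and H-8a), placing H-5 cis to them as in the target, and because C5 is α to the ketone the pseudo-equatorial side chain can also be reached by base equilibration.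

Step 24
Reactants: 38 saturated ketone
Product: 40 enol triflate, via potassium enolate 39 (not isolated)
Conditions: KN(SiMe3)2, THF, −78 °C; then PhNTf2
Reagents that add atoms: N-phenylbis(trifluoromethanesulfonimide) FC(F)(F)S(=O)(=O)N(c1ccccc1)S(=O)(=O)C(F)(F)F
Why: Kinetic deprotonation occurs at the unhindered C7 methylene and not at the neopentyl, trisubstituted C5, and O-sulfonylation of the enolate gives the enol triflate with the double bond where the target has it.

Step 25
Reactants: 40 enol triflate
Product: 41 silylated methyl alkene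
Conditions: MeMgBr, Fe(acac)3 (5 mol %), THF/NMP, −30 to 0 °C
Reagents that add atoms: methylmagnesium bromide C[Mg]Br
Why: Iron-catalysed cross-coupling of the alkenyl triflate with the methyl Grignard reagent (Kumada type) replaces triflate by methyl without moving the double bond, and silyl ethers are inert.

Step 26
Reactants: 41 silylated methyl alkene
Product: 42 triol
Conditions: Bu4NF, THF, 50 °C
Reagents that add atoms: none
Why: Fluoride cleaves all three silyl ethers (Si–F bond formation), heat being needed for the two tertiary ones.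

Step 27
Reactants: 42 triol
Product: 43 target
Conditions: Dess–Martin periodinane, NaHCO3, CH2Cl2, 0 °C to rt
Reagents that add atoms: none
Why: Dess–Martin oxidation of the single secondary alcohol gives the oxepanone, tertiary alcohols and the trisubstituted alkene being inert.

**Compound list**

1 | geranylacetone, (E)-6,10-dimethylundeca-5,9-dien-2-one | CC(C)=CCC/C(C)=C/CCC(C)=O | starting material
2 | terminal monoepoxide, (E)-8-[(2S)-3,3-dimethyloxiran-2-yl]-6-methyloct-5-en-2-one | CC(=O)CC/C=C(\C)CC[C@@H]1OC1(C)C | intermediate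
3 | internal monoepoxide, 4-[(2S,3S)-3-methyl-3-(4-methylpent-3-en-1-yl)oxiran-2-yl]butan-2-one | CC(=O)CC[C@@H]1O[C@@]1(C)CCC=C(C)C | intermediate
4 | (S,S,S)-diepoxy ketone, 4-[(2S,3S)-3-{2-[(2S)-3,3-dimethyloxiran-2-yl]ethyl}-3-methyloxiran-2-yl]butan-2-one | CC(=O)CC[C@@H]1O[C@@]1(C)CC[C@@H]1OC1(C)C | intermediate
5 | benzyloxyacetaldehyde | O=CCOCc1ccccc1 | starting material
6 | lithium enolate of 4 on the methyl side | C=C(O[Li])CC[C@@H]1O[C@@]1(C)CC[C@@H]1OC1(C)C | intermediate
7 | aldol adduct, 1-(benzyloxy)-2-hydroxyheptan-4-one carrying the diepoxide of 4 at C7 (both carbinol epimers) | O=C(CC(O)COCc1ccccc1)CC[C@@H]1O[C@@]1(C)CC[C@@H]1OC1(C)C | intermediate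
8 | mesylate of 7 | O=C(CC(OS(C)(=O)=O)COCc1ccccc1)CC[C@@H]1O[C@@]1(C)CC[C@@H]1OC1(C)C | intermediate
9 | (E)-enone, (E)-1-(benzyloxy)hept-2-en-4-one carrying the diepoxide at C7 | O=C(/C=C/COCc1ccccc1)CC[C@@H]1O[C@@]1(C)CC[C@@H]1OC1(C)C | intermediate
10 | (Z)-triethylsilyl enol ether, triethyl{[(3Z)-1-(benzyloxy)-7-[(2S,3S)-3-{2-[(2S)-3,3-dimethyloxiran-2-yl]ethyl}-3-methyloxiran-2-yl]hept-3-en-4-yl]oxy}silane | c1ccccc1COCC/C=C(\O[Si](CC)(CC)CC)CC[C@@H]1O[C@@]1(C)CC[C@@H]1OC1(C)C | intermediate
11 | epoxonium triflate: oxirane fused through O+ to a tetrahydropyran that bears the triethylsilyloxy group, enol silane chain intact | c1ccccc1COCC/C=C(\O[Si](CC)(CC)CC)CC[C@@H]1[O+]2C(C)(C)[C@@H](O[Si](CC)(CC)CC)CC[C@@]12C.[O-]S(=O)(=O)C(F)(F)F | intermediate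
12 | silyloxocarbenium triflate of 13 | c1ccccc1COCC[C@H]1[C@]2(C)CC[C@H](O[Si](CC)(CC)CC)C(C)(C)O[C@H]2CCC1=[O+][Si](CC)(CC)CC.[O-]S(=O)(=O)C(F)(F)F | intermediate
13 | (3S,5aS,6S,9aS)-6-[2-(benzyloxy)ethyl]-2,2,5a-trimethyl-3-(triethylsilyloxy)octahydro-1-benzoxepin-7(2H)-one | c1ccccc1COCC[C@H]1[C@]2(C)CC[C@H](O[Si](CC)(CC)CC)C(C)(C)O[C@H]2CCC1=O | intermediate
14 | (3S,5aS,6S,7R,9aS)-6-[2-(benzyloxy)ethyl]-2,2,5a,7-tetramethyl-3-(triethylsilyloxy)decahydro-1-benzoxepin-7-ol (axial hydroxyl) | c1ccccc1COCC[C@H]1[C@]2(C)CC[C@H](O[Si](CC)(CC)CC)C(C)(C)O[C@H]2CC[C@@]1(C)O | intermediate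
15 | 3,7-bis(triethylsilyl) ether of 14 | c1ccccc1COCC[C@H]1[C@]2(C)CC[C@H](O[Si](CC)(CC)CC)C(C)(C)O[C@H]2CC[C@@]1(C)O[Si](CC)(CC)CC | intermediate
16 | primary alcohol, 2-[(3S,5aS,6S,7R,9aS)-2,2,5a,7-tetramethyl-3,7-bis(triethylsilyloxy)decahydro-1-benzoxepin-6-yl]ethanol | OCC[C@H]1[C@]2(C)CC[C@H](O[Si](CC)(CC)CC)C(C)(C)O[C@H]2CC[C@@]1(C)O[Si](CC)(CC)CC | intermediate
17 | aldehyde, the corresponding acetaldehyde | O=CC[C@H]1[C@]2(C)CC[C@H](O[Si](CC)(CC)CC)C(C)(C)O[C@H]2CC[C@@]1(C)O[Si](CC)(CC)CC | intermediate
18 | (S)-(−)-limonene | CC1=CC[C@H](CC1)C(C)=C | starting material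
19 | ozonide (1,2,4-trioxolane) of the ring alkene of 18 | CC12CC[C@H](C(C)=C)CC(OO1)O2 | intermediate
20 | (S)-6-oxo-3-(prop-1-en-2-yl)heptanal | O=CC[C@H](CCC(C)=O)C(C)=C | intermediate
21 | aldol, 2-hydroxy-2-methyl-5-(prop-1-en-2-yl)cyclopentane-1-carbaldehyde | O=CC1C(C)(O)CC[C@@H]1C(C)=C | intermediate
22 | (R)-2-methyl-5-(prop-1-en-2-yl)cyclopent-1-ene-1-carbaldehyde | O=CC1=C(C)CC[C@@H]1C(C)=C | intermediate
23 | (1R,2R,5S)-5-methyl-2-(prop-1-en-2-yl)-6-oxabicyclo[3.1.0]hexane-1-carbaldehyde (epoxide oxygen trans to isopropenyl) | O=C[C@]32[C@H](CC[C@]2(C)O3)C(C)=C | intermediate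
24 | 1-[(1S,2R,5S)-5-methyl-2-(prop-1-en-2-yl)-6-oxabicyclo[3.1.0]hexan-1-yl]ethanol (both carbinol epimers) | CC(O)[C@]32[C@H](CC[C@]2(C)O3)C(C)=C | intermediate
25 | 1-[(1R,2R,5S)-5-methyl-2-(prop-1-en-2-yl)-6-oxabicyclo[3.1.0]hexan-1-yl]ethanone | CC(=O)[C@]32[C@H](CC[C@]2(C)O3)C(C)=C | intermediate
26 | lithium enolate of 25 | C=C(O[Li])[C@]32[C@H](CC[C@]2(C)O3)C(C)=C | intermediate
27 | 3-hydroxy-1-[(1R,2R,5S)-5-methyl-2-(prop-1-en-2-yl)-6-oxabicyclo[3.1.0]hexan-1-yl]pent-4-en-1-one (both carbinol epimers) | C=CC(O)CC(=O)[C@]32[C@H](CC[C@]2(C)O3)C(C)=C | intermediate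
28 | (1S,3aR,8aR)-1,8a-epoxy-6-hydroxy-1,4-dimethyl-2,3,3a,6,7,8a-hexahydroazulen-8(1H)-one (epoxide oxygen cis to H-3a; C6 epimers) | OC1CC(=O)[C@]32[C@H](CC[C@]2(C)O3)C(C)=C1 | intermediate
29 | hydrazone of 28 | OC1CC(=NN)[C@]32[C@H](CC[C@]2(C)O3)C(C)=C1 | intermediate
30 | (1S,3aR)-1,4-dimethyl-1,2,3,3a,6,7-hexahydroazulene-1,6-diol (C6 epimers) | OC1CC=C2[C@H](CC[C@]2(C)O)C(C)=C1 | intermediate
31 | (1S,3aR)-1-hydroxy-1,4-dimethyl-2,3,3a,7-tetrahydroazulen-6(1H)-one | O=C1CC=C2[C@H](CC[C@]2(C)O)C(C)=C1 | intermediate
32 | (1S,3aS,8aS)-1-hydroxy-1,4-dimethyl-2,3,3a,7,8,8a-hexahydroazulen-6(1H)-one (cis-fused, OH cis to both fusion hydrogens) | O=C1CC[C@H]2[C@H](CC[C@]2(C)O)C(C)=C1 | intermediate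
33 | (1S,3aS,8aS)-1,4,4-trimethyl-1,6-bis(trimethylsilyloxy)-1,2,3,3a,4,7,8,8a-octahydroazulene | C[Si](C)(C)OC1CC[C@H]2[C@H](CC[C@]2(C)O[Si](C)(C)C)C(C)(C)C=1 | intermediate
34 | lithium enolate from 33 (C5=C6 enolate, C1–OSiMe3 kept) | [Li]OC1CC[C@H]2[C@H](CC[C@]2(C)O[Si](C)(C)C)C(C)(C)C=1 | intermediate
35 | coupled aldol: C5 of the 1-(trimethylsilyloxy)-1,4,4-trimethylhydroazulen-6-one bonded to CH(OH)–CH2–C6 of the benzoxepane of 17 (epimers at C5 and the carbinol) | O=C1CC[C@H]2[C@H](CC[C@]2(C)O[Si](C)(C)C)C(C)(C)C1C(O)C[C@H]1[C@]2(C)CC[C@H](O[Si](CC)(CC)CC)C(C)(C)O[C@H]2CC[C@@]1(C)O[Si](CC)(CC)CC | intermediate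
36 | mesylate of 35 | O=C1CC[C@H]2[C@H](CC[C@]2(C)O[Si](C)(C)C)C(C)(C)C1C(OS(C)(=O)=O)C[C@H]1[C@]2(C)CC[C@H](O[Si](CC)(CC)CC)C(C)(C)O[C@H]2CC[C@@]1(C)O[Si](CC)(CC)CC | intermediate
37 | alkylidene ketone: C5=CH–CH2 link between the two halves (either alkene geometry) | O=C1CC[C@H]2[C@H](CC[C@]2(C)O[Si](C)(C)C)C(C)(C)C1=CC[C@H]1[C@]2(C)CC[C@H](O[Si](CC)(CC)CC)C(C)(C)O[C@H]2CC[C@@]1(C)O[Si](CC)(CC)CC | intermediate
38 | saturated ketone: hydroazulen-6-one joined at C5 through CH2CH2 to C6 of the benzoxepane, H-5 cis to H-3a and H-8a | O=C1CC[C@H]2[C@H](CC[C@]2(C)O[Si](C)(C)C)C(C)(C)[C@@H]1CC[C@H]1[C@]2(C)CC[C@H](O[Si](CC)(CC)CC)C(C)(C)O[C@H]2CC[C@@]1(C)O[Si](CC)(CC)CC | intermediate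
39 | potassium enolate of 38 (C6=C7) | [K]OC1=CC[C@H]2[C@H](CC[C@]2(C)O[Si](C)(C)C)C(C)(C)[C@@H]1CC[C@H]1[C@]2(C)CC[C@H](O[Si](CC)(CC)CC)C(C)(C)O[C@H]2CC[C@@]1(C)O[Si](CC)(CC)CC | intermediate
40 | enol triflate (C6–OTf, C6=C7) | FC(F)(F)S(=O)(=O)OC1=CC[C@H]2[C@H](CC[C@]2(C)O[Si](C)(C)C)C(C)(C)[C@@H]1CC[C@H]1[C@]2(C)CC[C@H](O[Si](CC)(CC)CC)C(C)(C)O[C@H]2CC[C@@]1(C)O[Si](CC)(CC)CC | intermediate
41 | silylated methyl alkene (target skeleton with C3–OSiEt3, C7–OSiEt3 on the benzoxepane and C1–OSiMe3 on the hydroazulene) | CC1=CC[C@H]2[C@H](CC[C@]2(C)O[Si](C)(C)C)C(C)(C)[C@@H]1CC[C@H]1[C@]2(C)CC[C@H](O[Si](CC)(CC)CC)C(C)(C)O[C@H]2CC[C@@]1(C)O[Si](CC)(CC)CC | intermediate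
42 | triol, the (3S)-carbinol of the target | CC1=CC[C@H]2[C@H](CC[C@]2(C)O)C(C)(C)[C@@H]1CC[C@H]1[C@]2(C)CC[C@H](O)C(C)(C)O[C@H]2CC[C@@]1(C)O | intermediate
43 | (5aS,6S,7R,9aS)-7-hydroxy-6-{2-[(1S,3aS,5R,8aS)-1-hydroxy-1,4,4,6-tetramethyl-1,2,3,3a,4,5,8,8a-octahydroazulen-5-yl]ethyl}-2,2,5a,7-tetramethyloctahydro-1-benzoxepin-3(2H)-one | CC1=CC[C@H]2[C@H](CC[C@]2(C)O)C(C)(C)[C@@H]1CC[C@H]1[C@]2(C)CCC(=O)C(C)(C)O[C@H]2CC[C@@]1(C)O | target

**Step count and risk**

Total: 27 steps. Longest linear sequence: 18 steps (steps 10–27, from (S)-limonene); the ring A/B branch runs 16 steps (steps 1–9 and 21–27).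

Three steps most likely to fail:

Step 5. What may go wrong: the silylated epoxide may collapse by proton loss or a 1,2-shift before the carbon–carbon bond forms, the enol silane may be lost to adventitious acid, or closure through a boat may put the arm axial. The fallback changes the terminating nucleophile to an allylsilane, the classical terminator of cation–olefin cyclisations. Setting out from 10, MeLi followed by PhNTf2 would give the (Z)-enol triflate F1. Coupling of F1 with Me3SiCH2MgCl under Pd(PPh3)4 catalysis would give the (Z)-allylsilane F2. Treatment of F2 with Et3SiOTf and 2,6-di-tert-butyl-4-methylpyridine at −78 °C should give the same trans-fused bicycle with an exocyclic methylene in place of the ketone, the methylene bicycle F3. Ozonolysis of F3 (O3; Me2S) comes back to the route at 13.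

Step 17. What may go wrong: hydrazone formation at the hindered ketone may be slow, and the β-hydroxy hydrazone may be diverted (pyrazoline formation, retro-aldol cleavage) or reduced instead of fragmenting. The fallback opens the epoxide by a radical fragmentation. Setting out from 28, t-BuMe2SiOTf and 2,6-lutidine would give the silyl ether F4, and NaBH4 would reduce its ketone to the epoxy alcohol F5. 1,1'-Thiocarbonyldiimidazole would convert F5 into the imidazolyl thiocarbonate F6. Bu3SnH with AIBN would generate the carbinyl radical, which opens the neighbouring epoxide and, after hydrogen transfer to oxygen, gives the transposed allylic alcohol F7. Bu4NF then comes back to the route at 30.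

Step 23. What may go wrong: hydrogen may be delivered to the other face of the exocyclic alkene, or with poor facial selectivity, and base equilibration may not favour the needed epimer.

**Further compounds**

F1 | step 5 | (Z)-enol triflate, 1-(benzyloxy)hept-3-en-4-yl triflate carrying the diepoxide at C7 | c1ccccc1COCC/C=C(\OS(=O)(=O)C(F)(F)F)CC[C@@H]1O[C@@]1(C)CC[C@@H]1OC1(C)C
F2 | step 5 | (Z)-allylsilane, trimethylsilylmethyl in place of the triflate of F1 | c1ccccc1COCC/C=C(\C[Si](C)(C)C)CC[C@@H]1O[C@@]1(C)CC[C@@H]1OC1(C)C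
F3 | step 5 | methylene bicycle, 7-methylidene analogue of 13 | c1ccccc1COCC[C@H]1[C@]2(C)CC[C@H](O[Si](CC)(CC)CC)C(C)(C)O[C@H]2CCC1=C
F4 | step 17 | silyl ether, 6-O-tert-butyldimethylsilyl derivative of 28 | CC(C)(C)[Si](C)(C)OC1CC(=O)[C@]32[C@H](CC[C@]2(C)O3)C(C)=C1
F5 | step 17 | epoxy alcohol, 8-hydroxy compound from F4 | CC(C)(C)[Si](C)(C)OC1CC(O)[C@]32[C@H](CC[C@]2(C)O3)C(C)=C1
F6 | step 17 | imidazolyl thiocarbonate of F5 | CC(C)(C)[Si](C)(C)OC1CC(OC(=S)n4ccnc4)[C@]32[C@H](CC[C@]2(C)O3)C(C)=C1
F7 | step 17 | transposed allylic alcohol, 6-O-tert-butyldimethylsilyl ether of 30 | CC(C)(C)[Si](C)(C)OC1CC=C2[C@H](CC[C@]2(C)O)C(C)=C1
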